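**Retrosynthetic overview**

- The target is cut at C5–C6 of the side chain (C1 = benzylic CH2, C2 = carbinol carbon, C14 = terminal CH3). It comes from a C5=C6 alkene made by cross-metathesis of an aryl-substituted hex-5-en-2-ol with dec-1-ene, with hydrogenation in the same flask.
- Enabling feature: C5 and C6 are plain CH2 groups in the unbranched, heteroatom-free C3–C14 segment, three bonds beyond the C2 carbinol and well away from the benzene ring (the only ring). A C5=C6 double bond is therefore a traceless handle, and the H2/Pd that removes it also cleaves the O-benzyl group that keeps the two ring oxygens different.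
- The alkenol comes from an aryl Grignard reagent and (S)-2-(but-3-enyl)oxirane (aryl–C1 bond; the C2 configuration is bought with the epoxide). The acetate is put on by a silyl-to-acetyl exchange at the phenoxide.
- The arene comes from 5-bromoresorcinol, desymmetrised as benzyl and silyl ethers. No ring is formed in the route; the benzene ring is carried from the starting material.

Key step: step 5

Remark: the carbinol carbon C2 is S in the target; the alkene formed in step 5 is expected as an E/Z mixture (drawn E), and its geometry is erased in the same step.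

**Step 1**
Reactants: 1 5-bromobenzene-1,3-diol (5-bromoresorcinol)
Product: 2 3-(benzyloxy)-5-bromophenol
Conditions: BnBr (1.0 equiv), K2CO3 (1.0 equiv), acetone, reflux; chromatography, unreacted 1 recovered
Reagents that add atoms: benzyl bromide, BrCc1ccccc1
Why: Williamson ether synthesis on a symmetric diphenol with one equivalent of benzyl bromide should give the mono-ether as the main component of a statistical mixture whose three members differ by one free OH each and are easily separated.

**Step 2**
Reactants: 2 3-(benzyloxy)-5-bromophenol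
Product: 3 [3-(benzyloxy)-5-bromophenoxy](tert-butyl)dimethylsilane
Conditions: TBSCl, imidazole, DMF, rt
Reagents that add atoms: tert-butyldimethylsilyl chloride, CC(C)(C)[Si](C)(C)Cl
Why: Imidazole-promoted O-silylation of a phenol masks the acidic OH for the Grignard step with a group that is orthogonal to the benzyl ether.

**Step 3**
Reactants: 3 [3-(benzyloxy)-5-bromophenoxy](tert-butyl)dimethylsilane; 4 (2S)-2-(but-3-en-1-yl)oxirane
Product: 6 (2S)-1-{3-(benzyloxy)-5-[(tert-butyldimethylsilyl)oxy]phenyl}hex-5-en-2-ol, via arylmagnesium bromide 5 (not isolated)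
Conditions: Mg, I2 (cat.), THF, 50 °C; then CuI (10 mol%), 4, THF, −30 → 0 °C; aq. NH4Cl
Reagents that add atoms: none
Why: Magnesium insertion followed by copper(I)-catalysed SN2 opening of the monosubstituted epoxide at its unsubstituted CH2 (Grignard/cuprate epoxide opening) forms the aryl–C1 bond; the C2 stereocentre is not created here but carried over unchanged from 4, since no bond to it is made or broken.

**Step 4**
Reactants: 6 (2S)-1-{3-(benzyloxy)-5-[(tert-butyldimethylsilyl)oxy]phenyl}hex-5-en-2-ol
Product: 8 3-(benzyloxy)-5-[(2S)-2-hydroxyhex-5-en-1-yl]phenyl acetate, via tetrabutylammonium phenoxide 7 (not isolated)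
Conditions: TBAF (1.05 equiv), THF, 0 °C; then Ac2O (1.2 equiv), 0 °C; aq. NH4Cl
Reagents that add atoms: acetic anhydride, CC(=O)OC(C)=O
Why: Fluoride desilylation of the aryl silyl ether liberates the phenoxide, which is acetylated in the same flask far faster than the neutral secondary alcohol (acyl transfer to the stronger nucleophile, no acylation catalyst present), so the ester should end up on the phenol oxygen only.

**Step 5**
Reactants: 8 3-(benzyloxy)-5-[(2S)-2-hydroxyhex-5-en-1-yl]phenyl acetate; 9 dec-1-ene
Product: 12 3-hydroxy-5-[(2S)-2-hydroxytetradecyl]phenyl acetate, via cross-metathesis alkene 10 (not isolated), via saturated benzyl ether 11 (not isolated)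
Conditions: 9 (4 equiv), Hoveyda–Grubbs II (3 mol%), EtOAc, 45 °C, N2 sweep; then 10% Pd/C, H2 (1 atm), rt, same flask
Reagents that add atoms: none
Why: Olefin cross-metathesis by the Chauvin mechanism ([2+2] cycloaddition of the Ru alkylidene to the terminal C=C of 8 and of 9, cycloreversion of the ruthenacyclobutanes, loss of ethylene) joins C5 of 8 to the CH carbon of 9 as the C5=C6 double bond of 10, and H2 over Pd/C in the same flask then saturates this alkene (11) and cleaves the aryl benzyl ether by hydrogenolysis to give 12. The closest known reaction type is the cross-metathesis of two unhindered terminal alkenes, one carrying a remote free hydroxyl, followed by one-pot Pd/C hydrogenation with concurrent O-debenzylation, as used for long-chain lipid alcohols. No ring is closed and no stereocentre is created: C2 lies three bonds from the reacting carbon and is untouched, and the E/Z geometry of 10 is erased by the hydrogenation. The step needs cross- over self-coupling, which should be secured by the fourfold excess of cheap 9 and by the reversibility of metathesis between two alkenes of the same unhindered terminal class, whose homodimers re-enter the cycle while ethylene is swept out. It also needs chemoselective reduction: C=C and ArO–CH2Ph react at 1 atm H2 in a non-nucleophilic solvent, whereas the aryl acetate, the arene and the C2–O bond (homobenzylic, not benzylic) should not, and the substrate has no other reducible group. In this one operation nine of the fourteen chain carbons are added, the chain reaches its final oxidation level and the second phenol is unmasked, so the product is the target itself.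

**Compound list**

1 | 5-bromobenzene-1,3-diol (5-bromoresorcinol) | Oc1cc(O)cc(Br)c1 | starting material
2 | 3-(benzyloxy)-5-bromophenol | Oc1cc(Br)cc(OCc2ccccc2)c1 | intermediate
3 | [3-(benzyloxy)-5-bromophenoxy](tert-butyl)dimethylsilane | CC(C)(C)[Si](C)(C)Oc1cc(Br)cc(OCc2ccccc2)c1 | intermediate
4 | (2S)-2-(but-3-en-1-yl)oxirane [(S)-1,2-epoxyhex-5-ene] | C=CCC[C@H]1CO1 | starting material
5 | {3-(benzyloxy)-5-[(tert-butyldimethylsilyl)oxy]phenyl}magnesium bromide | CC(C)(C)[Si](C)(C)Oc1cc([Mg]Br)cc(OCc2ccccc2)c1 | intermediate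
6 | (2S)-1-{3-(benzyloxy)-5-[(tert-butyldimethylsilyl)oxy]phenyl}hex-5-en-2-ol | C=CCC[C@H](O)Cc1cc(OCc2ccccc2)cc(O[Si](C)(C)C(C)(C)C)c1 | intermediate
7 | tetrabutylammonium 3-(benzyloxy)-5-[(2S)-2-hydroxyhex-5-en-1-yl]phenoxide | C=CCC[C@H](O)Cc1cc([O-])cc(OCc2ccccc2)c1.CCCC[N+](CCCC)(CCCC)CCCC | intermediate
8 | 3-(benzyloxy)-5-[(2S)-2-hydroxyhex-5-en-1-yl]phenyl acetate | C=CCC[C@H](O)Cc1cc(OCc2ccccc2)cc(OC(C)=O)c1 | intermediate
9 | dec-1-ene | C=CCCCCCCCC | starting material
10 | 3-(benzyloxy)-5-[(2S,5E)-2-hydroxytetradec-5-en-1-yl]phenyl acetate (E drawn, E/Z mixture expected) | CCCCCCCC/C=C/CC[C@H](O)Cc1cc(OCc2ccccc2)cc(OC(C)=O)c1 | intermediate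
11 | 3-(benzyloxy)-5-[(2S)-2-hydroxytetradecyl]phenyl acetate | CCCCCCCCCCCC[C@H](O)Cc1cc(OCc2ccccc2)cc(OC(C)=O)c1 | intermediate
12 | 3-hydroxy-5-[(2S)-2-hydroxytetradecyl]phenyl acetate | CCCCCCCCCCCC[C@H](O)Cc1cc(O)cc(OC(C)=O)c1 | target

**Step count and risks**

Total step count: 5. Longest linear sequence: 5 steps (1 → 2 → 3 → 6 → 8 → 12); 4 and 9 are used as bought.

Steps most likely to fail:

Step 5. Self-metathesis of 8 and ruthenium-hydride-induced migration of the terminal double bond before cross-metathesis may occur. The latter would give chain-length homologues that cannot be removed after hydrogenation. Ruthenium residues may also slow the hydrogenolysis. Fallback (Wittig olefination at the same bond, which cannot shift chain length), setting out from 6: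
- Oxidative cleavage of the terminal alkene (K2OsO4 cat., NaIO4, 2,6-lutidine, dioxane/H2O) should give the C5 aldehyde as its five-membered lactol (5S)-5-({3-(benzyloxy)-5-[(tert-butyldimethylsilyl)oxy]phenyl}methyl)oxolan-2-ol F1.
- An excess of nonylidenetriphenylphosphorane (from nonyltriphenylphosphonium bromide and NaHMDS, THF, −78 °C → rt) should open the lactol and form C5=C6, giving (2S,5Z)-1-{3-(benzyloxy)-5-[(tert-butyldimethylsilyl)oxy]phenyl}tetradec-5-en-2-ol F2.
- The silyl-to-acetyl exchange of step 4 (TBAF, then Ac2O) should pass through tetrabutylammonium 3-(benzyloxy)-5-[(2S,5Z)-2-hydroxytetradec-5-en-1-yl]phenoxide F3 to 3-(benzyloxy)-5-[(2S,5Z)-2-hydroxytetradec-5-en-1-yl]phenyl acetate F4.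
- Hydrogenation over Pd/C in EtOAc comes back to the route at 11 and goes on to 12.

Step 1. The second phenol is as nucleophilic as the first, so over-alkylation to the bis-ether lowers the mono-ether yield. Fallback, setting out from 1:
- Exhaustive benzylation (BnBr 2.2 equiv, K2CO3, DMF) gives 1,3-bis(benzyloxy)-5-bromobenzene F5.
- Nucleophilic mono-debenzylation with sodium ethanethiolate (DMF, 90 °C) follows; the phenoxide formed by the first SN2 cleavage makes the second ether a much poorer leaving group, so the reaction should stop at 2, where the route is rejoined.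

Step 4. Acetyl transfer to the secondary hydroxyl under the basic fluoride conditions, or fluoride- or acetate-mediated loss of the new aryl ester during the quench, may erode the chemoselectivity. Fallback (remove the need for chemoselectivity), setting out from 6:
- The secondary hydroxyl is masked as a hydrogenolysable carbonate (CbzCl, pyridine, DMAP cat., CH2Cl2), giving benzyl (2S)-1-{3-(benzyloxy)-5-[(tert-butyldimethylsilyl)oxy]phenyl}hex-5-en-2-yl carbonate F6.
- TBAF then Ac2O (an excess is now harmless) should give, through tetrabutylammonium 3-(benzyloxy)-5-[(2S)-2-{[(benzyloxy)carbonyl]oxy}hex-5-en-1-yl]phenoxide F7, the acetate 3-(benzyloxy)-5-[(2S)-2-{[(benzyloxy)carbonyl]oxy}hex-5-en-1-yl]phenyl acetate F8.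
- Cross-metathesis with 9 under the conditions of step 5 should give 3-(benzyloxy)-5-[(2S,5E)-2-{[(benzyloxy)carbonyl]oxy}tetradec-5-en-1-yl]phenyl acetate F9.
- The same H2/Pd-C treatment saturates the alkene to 3-(benzyloxy)-5-[(2S)-2-{[(benzyloxy)carbonyl]oxy}tetradecyl]phenyl acetate F10 and cleaves both the benzyl ether and the benzyl carbonate (with loss of CO2), coming back to the route at 12.

**Further compounds**

F1 | step 5 | (5S)-5-({3-(benzyloxy)-5-[(tert-butyldimethylsilyl)oxy]phenyl}methyl)oxolan-2-ol (anomer mixture) | OC1CC[C@@H](Cc2cc(OCc3ccccc3)cc(O[Si](C)(C)C(C)(C)C)c2)O1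
F2 | step 5 | (2S,5Z)-1-{3-(benzyloxy)-5-[(tert-butyldimethylsilyl)oxy]phenyl}tetradec-5-en-2-ol | CCCCCCCC/C=C\CC[C@H](O)Cc1cc(OCc2ccccc2)cc(O[Si](C)(C)C(C)(C)C)c1
F3 | step 5 | tetrabutylammonium 3-(benzyloxy)-5-[(2S,5Z)-2-hydroxytetradec-5-en-1-yl]phenoxide | CCCCCCCC/C=C\CC[C@H](O)Cc1cc([O-])cc(OCc2ccccc2)c1.CCCC[N+](CCCC)(CCCC)CCCC
F4 | step 5 | 3-(benzyloxy)-5-[(2S,5Z)-2-hydroxytetradec-5-en-1-yl]phenyl acetate | CCCCCCCC/C=C\CC[C@H](O)Cc1cc(OCc2ccccc2)cc(OC(C)=O)c1
F5 | step 1 | 1,3-bis(benzyloxy)-5-bromobenzene | Brc1cc(OCc2ccccc2)cc(OCc2ccccc2)c1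
F6 | step 4 | benzyl (2S)-1-{3-(benzyloxy)-5-[(tert-butyldimethylsilyl)oxy]phenyl}hex-5-en-2-yl carbonate | C=CCC[C@H](OC(=O)OCc1ccccc1)Cc1cc(OCc2ccccc2)cc(O[Si](C)(C)C(C)(C)C)c1
F7 | step 4 | tetrabutylammonium 3-(benzyloxy)-5-[(2S)-2-{[(benzyloxy)carbonyl]oxy}hex-5-en-1-yl]phenoxide | C=CCC[C@H](OC(=O)OCc1ccccc1)Cc1cc([O-])cc(OCc2ccccc2)c1.CCCC[N+](CCCC)(CCCC)CCCC
F8 | step 4 | 3-(benzyloxy)-5-[(2S)-2-{[(benzyloxy)carbonyl]oxy}hex-5-en-1-yl]phenyl acetate | C=CCC[C@H](OC(=O)OCc1ccccc1)Cc1cc(OCc2ccccc2)cc(OC(C)=O)c1
F9 | step 4 | 3-(benzyloxy)-5-[(2S,5E)-2-{[(benzyloxy)carbonyl]oxy}tetradec-5-en-1-yl]phenyl acetate | CCCCCCCC/C=C/CC[C@H](OC(=O)OCc1ccccc1)Cc1cc(OCc2ccccc2)cc(OC(C)=O)c1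
F10 | step 4 | 3-(benzyloxy)-5-[(2S)-2-{[(benzyloxy)carbonyl]oxy}tetradecyl]phenyl acetate | CCCCCCCCCCCC[C@H](OC(=O)OCc1ccccc1)Cc1cc(OCc2ccccc2)cc(OC(C)=O)c1
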